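**Strategy**

The route rests on annulating the whole α-methylene-γ-butyrolactone onto a preformed ten-membered carbocycle. The feature exploited is that the lactone carbinol carbon C6 is allylic to the ring alkene C4=C5: a cyclodeca-2,4,8-trienol holding the C4=C5–C6=C7 diene and a free C8 hydroxyl reacts with 2-bromoacrylic acid under palladium catalysis. Hydroxyl-directed carbopalladation joins the acrylate α-carbon to C7, and the C4–C6 π-allyl is closed by the carboxylate oxygen at C6. One operation thus creates the lactone ring, both ring-fusion stereocentres and leaves C4=C5 in place. The trienol arises from a vinylbutyrolactone aldol condensation, reduction, silylation and ring-closing metathesis.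

Key step: step 9

Remark: atoms carry germacrane labels throughout (ring C1–C10; C6 = lactone O–CH, C7 = ring-fusion CH, C8 = acyloxy CH, C11 = methylidene-bearing carbon, C12 = lactone C=O, C14 and C15 = CH2O carbons on C10 and C4). (R)-5-(Hydroxymethyl)oxolan-2-one is taken as a commercial chiral-pool material.

**Route**

Step 1
Reactants: 1 (5R)-5-(hydroxymethyl)oxolan-2-one
Product: 2 (2R)-5-oxooxolane-2-carbaldehyde
Conditions: Dess–Martin periodinane, CH2Cl2, 0 °C → rt; short silica pad, used crude
Reagents that add atoms: none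
Why: Dess–Martin oxidation takes the primary alcohol to the aldehyde under neutral conditions that should leave the lactone and the oxygenated stereocentre (the later C8) untouched.

Step 2
Reactants: 2 (2R)-5-oxooxolane-2-carbaldehyde
Product: 3 (5R)-5-ethenyloxolan-2-one
Conditions: Ph3PCH3Br, KN(SiMe3)2, THF, 0 °C; then 2, −78 → 0 °C
Reagents that add atoms: methyltriphenylphosphonium bromide, C[P+](c1ccccc1)(c1ccccc1)c1ccccc1.[Br-]
Why: Wittig methylenation with the unstabilised ylide at low temperature should be faster at the aldehyde than at the lactone carbonyl and faster than enolisation, so the stereocentre is kept.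

Step 3
Reactants: 4 triethyl phosphonoacetate; 5 3-bromo-1,1-dimethoxypropane
Product: 6 ethyl 2-(diethoxyphosphoryl)-5,5-dimethoxypentanoate (racemic)
Conditions: NaH, DMF, 0 °C; then 5, 70 °C (4 in excess)
Reagents that add atoms: none
Why: SN2 alkylation of the sodium phosphonoacetate by a primary bromide; excess 4 should limit dialkylation.

Step 4
Reactants: 6 ethyl 2-(diethoxyphosphoryl)-5,5-dimethoxypentanoate; 7 (E)-but-2-enal
Product: 9 ethyl (2E,4E)-2-(3-oxopropyl)hexa-2,4-dienoate, via dimethyl acetal 8 (not isolated)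
Conditions: NaH, THF, 0 °C → rt; then 1 M aq. HCl, rt
Reagents that add atoms: water, O
Why: Horner–Wadsworth–Emmons olefination of the enal should give mainly the trisubstituted enoate with the ester trans to the diene carbon (minor 2Z isomer removed by chromatography), and the acidic work-up hydrolyses the dimethyl acetal.

Step 5
Reactants: 3 (5R)-5-ethenyloxolan-2-one; 9 ethyl (2E,4E)-2-(3-oxopropyl)hexa-2,4-dienoate
Product: 12 ethyl (2E,4E)-2-{3-[(3E,5R)-5-ethenyl-2-oxooxolan-3-ylidene]propyl}hexa-2,4-dienoate, via aldolate 10 (not isolated), via mesylate 11 (not isolated)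
Conditions: LiN(i-Pr)2, THF, −78 °C; 9, −78 °C; MsCl, −78 → 0 °C; DBU, 0 °C → rt
Reagents that add atoms: none
Why: Aldol condensation in one pot (enolate addition, mesylation of the aldolate, E1cB elimination); the E-alkylidene lactone (chain cis to the ring CH2) is the thermodynamic product, and the γ-stereocentre is not involved.

Step 6
Reactants: 12 ethyl (2E,4E)-2-{3-[(3E,5R)-5-ethenyl-2-oxooxolan-3-ylidene]propyl}hexa-2,4-dienoate
Product: 13 (3R,5E,9E,11E)-5,9-bis(hydroxymethyl)trideca-1,5,9,11-tetraen-3-ol
Conditions: i-Bu2AlH (6 equiv), CH2Cl2, −78 → 0 °C; aq. KNaC4H4O6 work-up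
Reagents that add atoms: none
Why: 1,2-Reduction of the enoate and of the alkylidene lactone by the aluminium hydride should give both primary allylic alcohols and free the C8 carbinol without touching alkene geometry or the stereocentre.

Step 7
Reactants: 13 (3R,5E,9E,11E)-5,9-bis(hydroxymethyl)trideca-1,5,9,11-tetraen-3-ol
Product: 14 (3R,5E,9E,11E)-5,9-bis({[tert-butyl(dimethyl)silyl]oxy}methyl)trideca-1,5,9,11-tetraen-3-ol
Conditions: TBSCl (2.1 equiv), imidazole, CH2Cl2, −20 → 0 °C
Reagents that add atoms: tert-butyldimethylsilyl chloride, CC(C)(C)[Si](C)(C)Cl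
Why: Chemoselective silyl ether formation; the two primary allylic hydroxyls react much faster than the secondary one, which stays free for the key step.

Step 8
Reactants: 14 (3R,5E,9E,11E)-5,9-bis({[tert-butyl(dimethyl)silyl]oxy}methyl)trideca-1,5,9,11-tetraen-3-ol
Product: 15 (1R,2Z,4E,8E)-5,9-bis({[tert-butyl(dimethyl)silyl]oxy}methyl)cyclodeca-2,4,8-trien-1-ol (all three ring alkenes cis within the ring)
Conditions: second-generation Grubbs catalyst (H2IMes)(PCy3)Cl2Ru=CHPh (10 mol %), 1,4-benzoquinone (20 mol %), toluene (1 mM), 80 °C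
Reagents that add atoms: none
Why: Ring-closing metathesis; the catalyst should load on the vinyl group next to the free carbinol and close onto the methyl-capped diene terminus, the only disubstituted alkene, and the ten-membered ring can hold the new C6=C7 bond only as the cis alkene.

Step 9
Reactants: 15 (1R,2Z,4E,8E)-5,9-bis({[tert-butyl(dimethyl)silyl]oxy}methyl)cyclodeca-2,4,8-trien-1-ol; 16 2-bromoacrylic acid
Product: 17 (3aR,4R,6E,10E,11aR)-6,10-bis({[tert-butyl(dimethyl)silyl]oxy}methyl)-4-hydroxy-3-methylidene-3a,4,5,8,9,11a-hexahydrocyclodeca[b]furan-2(3H)-one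
Conditions: Pd(OAc)2 (10 mol %), P(2-furyl)3 (20 mol %), Ag2CO3 (1.5 equiv), MeCN, 60 °C
Reagents that add atoms: none
Why: Zerovalent palladium inserts into the C–Br bond of 16; the 1-carboxyvinyl divalent palladium species, held by the C8 hydroxyl, adds across C6=C7 with carbon going to C7 and palladium to C6, where it becomes the C4–C5–C6 π-allyl, and the carboxylate then attacks C6 and releases zerovalent palladium. The closest known reaction type is the Larock heteroannulation of 1,3-dienes by vinylic or aryl halides that carry a carboxylic acid. The γ-lactone closes in a 5-exo mode by O-attack at the proximal allyl terminus C6, so C4=C5 stays in the ten-membered ring with its geometry unchanged. C7 is set by syn carbopalladation on the alkene face reached through the five-membered Pd–C6–C7–C8–O chelate, which places C11 cis to O8, as in metal-alkoxide-directed additions to medium-ring allylic alcohols; C6 is set by carboxylate attack anti to palladium, which gives the trans ring fusion, and because zerovalent palladium can re-ionise the allylic lactone, the trans-fused isomer, expected to be the more stable, should prevail. The step needs regioselectivity for C7 over the fully substituted diene terminus C4, closure at C6 rather than C4 (five- versus seven-membered ring) and chemoselectivity for the diene over the trisubstituted C1=C10 alkene; substitution pattern, chelation and ring size should secure these.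

Step 10
Reactants: 17 (3aR,4R,6E,10E,11aR)-6,10-bis({[tert-butyl(dimethyl)silyl]oxy}methyl)-4-hydroxy-3-methylidene-3a,4,5,8,9,11a-hexahydrocyclodeca[b]furan-2(3H)-one; 18 3-methylbutanoic anhydride
Product: 19 (3aR,4R,6E,10E,11aR)-6,10-bis({[tert-butyl(dimethyl)silyl]oxy}methyl)-3-methylidene-2-oxo-2,3,3a,4,5,8,9,11a-octahydrocyclodeca[b]furan-4-yl 3-methylbutanoate
Conditions: Et3N, DMAP (cat.), CH2Cl2, 0 °C → rt
Reagents that add atoms: none
Why: DMAP-catalysed acylation of the only free hydroxyl; C8 is not a reacting centre, so its configuration is kept, and prompt acylation forestalls lactone migration to O8.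

Step 11
Reactants: 19 (3aR,4R,6E,10E,11aR)-6,10-bis({[tert-butyl(dimethyl)silyl]oxy}methyl)-3-methylidene-2-oxo-2,3,3a,4,5,8,9,11a-octahydrocyclodeca[b]furan-4-yl 3-methylbutanoate
Product: 20 (3aR,4R,6E,10E,11aR)-6,10-bis(hydroxymethyl)-3-methylidene-2-oxo-2,3,3a,4,5,8,9,11a-octahydrocyclodeca[b]furan-4-yl 3-methylbutanoate (CNP0199826.1)
Conditions: HF·pyridine, pyridine, THF, 0 °C → rt
Reagents that add atoms: none
Why: Fluoride-mediated desilylation of the two primary silyl ethers under buffered conditions that should spare the ester, the α-methylene lactone and the allylic alcohols.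

**Compound list**

1 | (5R)-5-(hydroxymethyl)oxolan-2-one | OC[C@H]1CCC(=O)O1 | starting material
2 | (2R)-5-oxooxolane-2-carbaldehyde | O=C[C@H]1CCC(=O)O1 | intermediate
3 | (5R)-5-ethenyloxolan-2-one | C=C[C@H]1CCC(=O)O1 | intermediate
4 | triethyl phosphonoacetate | CCOC(=O)CP(=O)(OCC)OCC | starting material
5 | 3-bromo-1,1-dimethoxypropane | COC(OC)CCBr | starting material
6 | ethyl 2-(diethoxyphosphoryl)-5,5-dimethoxypentanoate (racemic) | CCOC(=O)C(CCC(OC)OC)P(=O)(OCC)OCC | intermediate
7 | (E)-but-2-enal | C/C=C/C=O | starting material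
8 | ethyl (2E,4E)-2-(3,3-dimethoxypropyl)hexa-2,4-dienoate | COC(OC)CC/C(C(=O)OCC)=C\C=C\C | intermediate (not isolated)
9 | ethyl (2E,4E)-2-(3-oxopropyl)hexa-2,4-dienoate | O=CCC/C(C(=O)OCC)=C\C=C\C | intermediate
10 | ethyl (2E,4E)-2-{3-[(5R)-5-ethenyl-2-oxooxolan-3-yl]-3-hydroxypropyl}hexa-2,4-dienoate (present as its lithium alkoxide; mixture at the two new centres) | C=C[C@H]1CC(C(O)CC/C(C(=O)OCC)=C\C=C\C)C(=O)O1 | intermediate (not isolated)
11 | ethyl (2E,4E)-2-{3-[(5R)-5-ethenyl-2-oxooxolan-3-yl]-3-(methanesulfonyloxy)propyl}hexa-2,4-dienoate (mixture at the two new centres) | C=C[C@H]1CC(C(OS(C)(=O)=O)CC/C(C(=O)OCC)=C\C=C\C)C(=O)O1 | intermediate (not isolated)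
12 | ethyl (2E,4E)-2-{3-[(3E,5R)-5-ethenyl-2-oxooxolan-3-ylidene]propyl}hexa-2,4-dienoate | C=C[C@H]1C/C(=C\CC/C(C(=O)OCC)=C\C=C\C)C(=O)O1 | intermediate
13 | (3R,5E,9E,11E)-5,9-bis(hydroxymethyl)trideca-1,5,9,11-tetraen-3-ol | C=C[C@H](O)C/C(CO)=C\CC/C(CO)=C\C=C\C | intermediate
14 | (3R,5E,9E,11E)-5,9-bis({[tert-butyl(dimethyl)silyl]oxy}methyl)trideca-1,5,9,11-tetraen-3-ol | C=C[C@H](O)C/C(CO[Si](C)(C)C(C)(C)C)=C\CC/C(CO[Si](C)(C)C(C)(C)C)=C\C=C\C | intermediate
15 | (1R,2Z,4E,8E)-5,9-bis({[tert-butyl(dimethyl)silyl]oxy}methyl)cyclodeca-2,4,8-trien-1-ol | C1/C(CO[Si](C)(C)C(C)(C)C)=C\C=C/[C@H](O)C/C(CO[Si](C)(C)C(C)(C)C)=C\C1 | intermediate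
16 | 2-bromoacrylic acid | C=C(Br)C(=O)O | starting material
17 | (3aR,4R,6E,10E,11aR)-6,10-bis({[tert-butyl(dimethyl)silyl]oxy}methyl)-4-hydroxy-3-methylidene-3a,4,5,8,9,11a-hexahydrocyclodeca[b]furan-2(3H)-one | C=C1C(=O)O[C@@H]2/C=C(/CO[Si](C)(C)C(C)(C)C)CC/C=C(/CO[Si](C)(C)C(C)(C)C)C[C@@H](O)[C@@H]12 | intermediate
18 | 3-methylbutanoic anhydride | CC(C)CC(=O)OC(=O)CC(C)C | starting material
19 | (3aR,4R,6E,10E,11aR)-6,10-bis({[tert-butyl(dimethyl)silyl]oxy}methyl)-3-methylidene-2-oxo-2,3,3a,4,5,8,9,11a-octahydrocyclodeca[b]furan-4-yl 3-methylbutanoate | C=C1C(=O)O[C@@H]2/C=C(/CO[Si](C)(C)C(C)(C)C)CC/C=C(/CO[Si](C)(C)C(C)(C)C)C[C@@H](OC(=O)CC(C)C)[C@@H]12 | intermediate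
20 | (3aR,4R,6E,10E,11aR)-6,10-bis(hydroxymethyl)-3-methylidene-2-oxo-2,3,3a,4,5,8,9,11a-octahydrocyclodeca[b]furan-4-yl 3-methylbutanoate | C=C1C(=O)O[C@@H]2/C=C(/CO)CC/C=C(/CO)C[C@@H](OC(=O)CC(C)C)[C@@H]12 | target

**Count and risks**

Total step count: 11. Longest linear sequence: 9 steps (1 → 20 through steps 1, 2 and 5–11; the branch from 4 through steps 3, 4 and 5–11 is equally long).

Steps most likely to fail:

Step 9. Carbon delivery may occur on the wrong alkene face. Inner-sphere C–O bond formation may give the cis ring fusion. Palladium may dehydrogenate the C8 carbinol, or insertion into the internal diene may be too slow. The fallback keeps the one-operation annulation but changes the mechanism to a radical–cation one. Setting out from 15, Mn(OAc)3·2H2O with excess malonic acid in AcOH–MeCN at 40 °C should add the malonyl radical to the diene terminus C7; trivalent manganese then oxidises the allyl radical, and one carboxyl captures the cation at C6 to give the trans-fused (3aR,4R,6E,10E,11aR)-6,10-bis({[tert-butyl(dimethyl)silyl]oxy}methyl)-4-hydroxy-2-oxo-2,3,3a,4,5,8,9,11a-octahydrocyclodeca[b]furan-3-carboxylic acid F1. Decarboxylative Mannich methylenation of F1 (paraformaldehyde, Et2NH, THF, 65 °C) comes back to the route at 17.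

Step 8. Intermolecular metathesis may give oligomers. Ring-contracting metathesis at the trisubstituted C4=C5 or C1=C10 alkenes may give eight- or six-membered rings. Ruthenium hydrides may isomerise the allylic alcohol. The fallback closes the ring at the lactone stage. There both trisubstituted alkenes are acceptor-substituted and should be inert to the ruthenium alkylidene, and the butyrolactone ties C8 to C10. Setting out from 12, the same catalyst in dilute toluene at 80 °C should give ethyl (1E,5E,7Z,9R)-11-oxo-10-oxabicyclo[7.2.1]dodeca-1,5,7-triene-5-carboxylate F2. Reduction of F2 with i-Bu2AlH should give (1R,2Z,4E,8E)-5,9-bis(hydroxymethyl)cyclodeca-2,4,8-trien-1-ol F3. Bis-silylation of F3 under the conditions of step 7 comes back to the route at 15.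

Step 5. The enolisable aldehyde may transfer a proton to the lactone enolate. Retro-aldol cleavage may occur during mesylation. The elimination may not be fully E-selective. The fallback replaces the aldol condensation by a phosphonate olefination. Setting out from 3, LiN(i-Pr)2 (2.2 equiv) and ClP(O)(OEt)2 in THF (−78 °C → rt; enol phosphate formation and 1,3-phosphorus shift) should give diethyl [(5R)-5-ethenyl-2-oxooxolan-3-yl]phosphonate F4. Horner–Wadsworth–Emmons reaction of F4 with 9 (NaH, THF, 0 °C → rt) comes back to the route at 12.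

Further compounds

F1 | step 9 | (3aR,4R,6E,10E,11aR)-6,10-bis({[tert-butyl(dimethyl)silyl]oxy}methyl)-4-hydroxy-2-oxo-2,3,3a,4,5,8,9,11a-octahydrocyclodeca[b]furan-3-carboxylic acid (C3 epimers) | OC(=O)C1C(=O)O[C@@H]2/C=C(/CO[Si](C)(C)C(C)(C)C)CC/C=C(/CO[Si](C)(C)C(C)(C)C)C[C@@H](O)[C@@H]12
F2 | step 8 | ethyl (1E,5E,7Z,9R)-11-oxo-10-oxabicyclo[7.2.1]dodeca-1,5,7-triene-5-carboxylate | CCOC(=O)/C1=C/C=C\[C@H]2C/C(=C\CC1)C(=O)O2
F3 | step 8 | (1R,2Z,4E,8E)-5,9-bis(hydroxymethyl)cyclodeca-2,4,8-trien-1-ol | C1/C(CO)=C\C=C/[C@H](O)C/C(CO)=C\C1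
F4 | step 5 | diethyl [(5R)-5-ethenyl-2-oxooxolan-3-yl]phosphonate (C3 epimers) | C=C[C@H]1CC(P(=O)(OCC)OCC)C(=O)O1
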